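(Readings and results were generated by integration from invented constants; noise was put on by code.)

Slowness comes first: in the north run 22.8% of the substrate still stands after 20.0 h. The reckoning assumes that the catalyst intermediate breaks down fast, so the catalyst waits free and each substrate entering the round leaves at once as target.

| setting | north | noon | midnight |
|---|---|---|---|
| substrate | 0.25 M | 0.25 M | 0.25 M |
| precatalyst | 1.2 mM | 2.5 mM | 2.5 mM |
| temperature | 90 °C |  |  |
| remark | run made earlier | at 150 °C throughout | at 90 °C until 20 h, from then on at 150 °C |
| time |  | 4.0 d | 4.0 d |

- north (time / h: target / %, substrate / %): 1.50: 3.3, 95.1; 3.00: 8.7, 87.2; 5.00: 12.9, 76.9; 10.0: 20.1, 52.8; 20.0: 23.7, 22.8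

(standard deviation of a reading: 1 percentage point)

- in percentages every species weighs as the substrate in it: one side product counts as two
- the numbers in the tables scatter by 1 percentage point (one standard deviation)
- steps thought possible: catalyst intermediate -> free catalyst + target; substrate + target -> side product; substrate + free catalyst -> catalyst intermediate; precatalyst <-> free catalyst
- the earlier runs do not show what temperature does; that part of a forecast is a guess
- no earlier run changes the charge of precatalyst; that part of a forecast is a guess

- the flask that ends with the higher amount of target, in percent of the substrate charged, or "neither" when 2 percentage points or less lies between them (noon / midnight / neither)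
- final target, as a percentage of the substrate charged, in noon
- final target, as a percentage of the substrate charged, in midnight

Write s and p for the fractions of the charge standing as substrate and target. One side product uses one substrate and one target, so over an interval the target made is substrate lost plus target gained, divided by 2. In the north run, target made per unit of s comes to 0.0442 h⁻¹ between 3.00 h and 5.00 h, and 0.0444 h⁻¹ between 10.0 h and 20.0 h, about the same. The catalytic path thus reads as pseudo-first-order, k·s, while the side step goes as k′·s·p.

Target made over target eaten is then a/p, with a = k/k′, and s cancels, so while a stays fixed the clock drops out of where target ends. Between the last two north readings, a reads 27.9%, a reading that carries their scatter: this is the selectivity factor, the target fraction at which target is eaten as fast as it is made. Integrating gives 1 − s = −p − 2a·ln(1 − p/a).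

If k follows the precatalyst charge, which is a guess, a becomes 58.1%, and at s = 0 the rule ends target at 40.8% at 90 °C. For midnight the reckoning takes k as 0.0926 h⁻¹, so at 20 h it puts substrate between 4.27% and 15.7%, and, on the guess that the little remaining after the change of temperature moves target by little, it puts midnight's end near 40.8%. Noon spends its whole course at 150 °C, where a is unread; the guess is that a falls, which puts noon below midnight.

The forecast gives midnight, with 32% for noon and 41% for midnight, on the ground that “The uncatalysed bimolecular side step probably has the higher activation energy”.

The flasks give midnight as the higher: 26.2% in noon and 40.1% in midnight.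

    catalyst intermediate → free catalyst + target (k = 3420 h⁻¹, Ea = 84.0 kJ mol⁻¹)
    substrate + target → side product (k = 0.645 M⁻¹ h⁻¹, Ea = 86.0 kJ mol⁻¹)
    substrate + free catalyst → catalyst intermediate (k = 41.7 M⁻¹ h⁻¹, Ea = 72.0 kJ mol⁻¹)
    precatalyst ⇌ free catalyst (K = 18.5, k = 1.59 h⁻¹, Ea = 117 kJ mol⁻¹, ΔH = −18.0 kJ mol⁻¹)
    (constants at 90 °C)

At 0.00632 d in noon the catalytic path took 1.5 times as much substrate as the side step, and target was made 1.53 times as fast as used up. The half-life of target under the side step then stood at 0.13 h, far shorter than the 4.0 d allowed. Noon's end, put into the rule, reads a = 29.7%, 0.511 times the value reckoned for 90 °C. Taken inversely with the substrate charge, since k′ counts in fractions of that charge, a is 120% for a neighbour of noon charged with 0.062 M; at that flask's end of 57.8% the rule counts 100% of its charge used, and its substrate stands at 0%.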